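The numbers of this flask were set for the occasion; what happens was integrated by code.

In this flask substrate attacks target with a constant of 120 L mol⁻¹ min⁻¹, larger than the 29 L mol⁻¹ min⁻¹ with which it makes target.

    substrate + reagent in the reaction phase → target (k1 = 29 L mol⁻¹ min⁻¹)
    substrate + target → side product (k2 = 120 L mol⁻¹ min⁻¹)
    target ⇌ product in the second phase, rate k3*([target] - [product in the second phase]/K3) per volume of the first phase (K3 = 0.64, k3 = 0.64 min⁻¹)
    target → decomposed product (k4 = 0.037 min⁻¹)
    reagent in the reaction phase ⇌ reagent in the second phase, rate k5*([reagent in the reaction phase] - [reagent in the second phase]/K5) per volume of the first phase (K5 = 4.2, k5 = 0.27 min⁻¹)
    reagent in the reaction phase ⇌ dormant form (K6 = 11, k6 = 0.13 min⁻¹)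
substrate 0.010 M (fed, over 12 min); reagent in the second phase 1.30 equiv; time 80 min; volume of the second phase over the first 1.0; the fed solution adds 0.25 times the starting volume
- percent here means substrate units held: one side product counts as two
- what is said of target includes product in the second phase
- amounts are per litre of the starting volume; all of the dose is in the solution fed
- in the second phase: reagent in the second phase, product in the second phase; everything else is in the first
- charges count per volume of the first phase; a concentration in a rate is the amount of a species over the volume of its own phase; every rate counts per litre of the first phase
- the reaction counts as stopped when no species that holds the substrate changes by six tenths of a point or more over the second half of the time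
- run time (flask): 80 min
* why nothing more happens at 80 min, or that something still does (forward and back rates have come level / all of the substrate has reacted / it is still moving)
* how much of the substrate has reacted by 80 min
* how much target there is at 80 min, in percent of the substrate charged
* amount of target if the flask were left three thousand times as long, in percent of the substrate charged

Write A for substrate, B for reaction-phase reagent and P for first-phase target, all as concentrations. Target forms at a rate proportional to A·B and is attacked at a rate proportional to A·P, so A cancels while it stays well above 3.08 × 10⁻⁴ M, the decomposition constant over the attack constant. P/B then freezes at the target ratio r, 29 L mol⁻¹ min⁻¹ over 120 L mol⁻¹ min⁻¹, or 0.242, the inverse of the selectivity factor.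

B is not constant, so a late level is reckoned for it. Attack outruns decomposition at the charged level, so each formation costs about two substrates, and full conversion spends about 0.5 equiv of reagent. The remainder, taken as spread at equilibrium over the dormant form and both phases, gives a late B of 4.17 × 10⁻⁴ M.

So late in the run substrate falls with a half-life near 28.7 min, and 2.37 such half-lives follow the feed, which leaves it still moving at the asked time. With target shared between the phases, r·B gives 1.90%, somewhat high if A has come down towards 3.08 × 10⁻⁴ M. Once substrate has reacted, decomposition, with its half-life of 19 min, shorter than the run, takes target to zero.

The forecast says it is still moving, with 91% reacted, 1.4% target, below the figure reckoned here, and 0% in the long run, because, in its words, “nearly every target formed is consumed as side product”.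

The flask gives it is still moving, 93.4% reacted, 1.57% target and 0% in the long run. At 14.3 min, attack uses first-phase target 16 times as fast as decomposition. At 12.0 min, with substrate at 71.9%, this flask reads P/B of 0.233, against r of 0.242. In the neighbour charged with 0.0040 M of substrate, r times its B of 1.97 × 10⁻⁴ M gives 2.25% target, and that neighbour holds 1.87%.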